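**Plan**

- Retrosynthesis: the acetate and isovalerate C–O bonds are cut first, the enal is traced back to a methyl acrylate, and the dihydrofuran ring is then opened by cutting O1–C2 and C2–C3 together.
- Enabling feature: C2 of the 2,3-dihydrobenzofuran lies between ring oxygen O1 and the oxygenated benzylic carbon C3 and carries the 1-formylvinyl group. C2 is therefore the allylic carbon of a 2-(oxymethyl)acrylate, a one-carbon unit that can be inserted between the phenol oxygen and the formyl carbon of a salicylaldehyde.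
- Forward: 4'-hydroxyacetophenone is reduced, silylated and ortho-formylated (the benzene ring is present from the start). A (4+1) annulation with the Boc carbonate of methyl 2-(hydroxymethyl)acrylate then closes the furan ring, the only ring made.
- End game: ester to allylic alcohol to enal, isovalerate at C3, then exchange of the side-chain silyl ether for the acetate.
- Stereochemistry: the side-chain (S) centre comes from asymmetric transfer hydrogenation; C2 (R) and C3 (S), trans, come from the chiral tertiary amine in the annulation.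

Key step: step 7

Assumption: one of the two cinchona pseudoenantiomers is taken to induce the (2R,3S) configuration; a calibration run settles the choice without changing the route.

**Route**

Step 1
Reactants: 1 4'-hydroxyacetophenone
Product: 2 1-[4-(tert-butyldimethylsilyloxy)phenyl]ethan-1-one
Conditions: TBSCl, imidazole, DMF, rt
Reagents that add atoms: tert-butyldimethylsilyl chloride, CC(C)(C)[Si](C)(C)Cl
Why: Routine silyl ether formation at the phenol; masking the acidic phenol keeps the ketone from being deactivated as its phenoxide in the following hydride transfer.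

Step 2
Reactants: 2 1-[4-(tert-butyldimethylsilyloxy)phenyl]ethan-1-one
Product: 3 (1S)-1-[4-(tert-butyldimethylsilyloxy)phenyl]ethan-1-ol
Conditions: RuCl[(S,S)-TsDPEN](p-cymene) (1 mol %), HCO2H/Et3N (5:2), 40 °C
Reagents that add atoms: none
Why: Noyori asymmetric transfer hydrogenation of an aryl methyl ketone; the (S,S)-TsDPEN ruthenium hydride should deliver hydrogen to the Re face through the six-membered transition state and give the (S)-carbinol, formic acid making the reduction irreversible.

Step 3
Reactants: 3 (1S)-1-[4-(tert-butyldimethylsilyloxy)phenyl]ethan-1-ol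
Product: 4 tert-butyl{4-[(1S)-1-(tert-butyldimethylsilyloxy)ethyl]phenoxy}dimethylsilane
Conditions: TBSCl, imidazole, DMF, rt
Reagents that add atoms: tert-butyldimethylsilyl chloride, CC(C)(C)[Si](C)(C)Cl
Why: Standard silylation of a secondary benzylic alcohol; only the O–H bond reacts, so the (S) centre is untouched.

Step 4
Reactants: 4 tert-butyl{4-[(1S)-1-(tert-butyldimethylsilyloxy)ethyl]phenoxy}dimethylsilane
Product: 5 4-[(1S)-1-(tert-butyldimethylsilyloxy)ethyl]phenol
Conditions: Cs2CO3 (0.5 equiv), DMF/H2O (10:1), rt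
Reagents that add atoms: none
Why: Chemoselective desilylation: aryl silyl ethers are cleaved by mild carbonate base much faster than alkyl silyl ethers because phenoxide is the better leaving group, so only the phenol should be freed.

Step 5
Reactants: 5 4-[(1S)-1-(tert-butyldimethylsilyloxy)ethyl]phenol
Product: 7 5-[(1S)-1-(tert-butyldimethylsilyloxy)ethyl]-2-hydroxybenzaldehyde, via hydroxymethylphenol 6 (not isolated)
Conditions: MgCl2, Et3N, (CH2O)n, THF, reflux; then cold dilute HCl
Reagents that add atoms: paraformaldehyde (as formaldehyde), C=O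
Why: Magnesium-mediated ortho-formylation of a phenol: the magnesium phenoxide directs formaldehyde to the ortho carbon (the para position is blocked), and hydroxymethylphenol 6 is oxidised in the flask by a second formaldehyde through hydride transfer.

Step 6
Reactants: 8 methyl 2-(hydroxymethyl)prop-2-enoate
Product: 9 methyl 2-{[(tert-butoxycarbonyl)oxy]methyl}prop-2-enoate
Conditions: Boc2O, DMAP (5 mol %), CH2Cl2, 0 °C → rt
Reagents that add atoms: di-tert-butyl dicarbonate, CC(C)(C)OC(=O)OC(=O)OC(C)(C)C
Why: DMAP-catalysed carbonate formation from the Morita–Baylis–Hillman alcohol, the usual preparation of such allylic carbonates.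

Step 7
Reactants: 7 5-[(1S)-1-(tert-butyldimethylsilyloxy)ethyl]-2-hydroxybenzaldehyde; 9 methyl 2-{[(tert-butoxycarbonyl)oxy]methyl}prop-2-enoate
Product: 12 methyl 2-{(2R,3S)-5-[(1S)-1-(tert-butyldimethylsilyloxy)ethyl]-3-hydroxy-2,3-dihydro-1-benzofuran-2-yl}prop-2-enoate, via ammonium ylide 10 (not isolated), via betaine 11 (not isolated)
Conditions: β-isocupreidine or α-isocupreine (20 mol %, pseudoenantiomer giving the (2R,3S) product), 9 (1.5 equiv), 4 Å MS, toluene, 0 °C → rt
Reagents that add atoms: none
Why: Proposed new method: the tertiary amine attacks the acrylate terminus of 9 (SN2'), the tert-butyl carbonate leaving group collapses to CO2 and tert-butoxide, and deprotonation at the N-bound carbon gives ylide 10, whose carbon adds reversibly to the aldehyde (C2–C3) to give betaine 11, in which the phenoxide displaces the ammonium group (O1–C2) with inversion and frees the catalyst. The closest known reactions are the phosphine- and amine-catalysed (4+1) annulations of Morita–Baylis–Hillman carbonates with ortho-hydroxyaryl imines, ortho-hydroxyaryl ketones and ortho-quinone methides, together with ammonium-ylide epoxidation of aldehydes; an amine is used because a phosphonium ylide would olefinate the aldehyde. The dihydrofuran, the only ring formed, closes in 5-exo-tet mode. C3 is set by the aldehyde face that the chiral ammonium ylide attacks (assisted by hydrogen bonding from the 6'-hydroxyl of the catalyst), and C2 by the configuration of the ammonium-bearing carbon of 11, inverted on closure; because the addition is reversible, the betaine that can close with the acrylate and the C3 oxygen on opposite faces should be drained to the trans ring. The step needs carbon attack on the aldehyde in preference to O-allylation, and five-membered closure in preference to epoxide formation or seven-membered SN2' closure: the ortho-phenoxide of the substrate is placed for the 5-exo closure and is a better nucleophile toward the allylic ammonium carbon than the alkoxide, while any O-allyl ether should re-enter the cycle by amine SN2' displacement of the aryloxide. The remote (1S) centre cannot steer the reaction, so catalyst control is required and the (2S,3R) product would be a diastereomer to be removed by chromatography.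

Step 8
Reactants: 12 methyl 2-{(2R,3S)-5-[(1S)-1-(tert-butyldimethylsilyloxy)ethyl]-3-hydroxy-2,3-dihydro-1-benzofuran-2-yl}prop-2-enoate
Product: 13 (2R,3S)-5-[(1S)-1-(tert-butyldimethylsilyloxy)ethyl]-2-(3-hydroxyprop-1-en-2-yl)-2,3-dihydro-1-benzofuran-3-ol
Conditions: (i-Bu)2AlH (4 equiv), CH2Cl2, −78 → 0 °C; aq. potassium sodium tartrate
Reagents that add atoms: none
Why: DIBAL reduces α,β-unsaturated esters by 1,2-addition to the allylic alcohol; the C3 hydroxyl is carried as its aluminium alkoxide, and neither the silyl ether nor the stereocentres are affected.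

Step 9
Reactants: 13 (2R,3S)-5-[(1S)-1-(tert-butyldimethylsilyloxy)ethyl]-2-(3-hydroxyprop-1-en-2-yl)-2,3-dihydro-1-benzofuran-3-ol
Product: 14 2-{(2R,3S)-5-[(1S)-1-(tert-butyldimethylsilyloxy)ethyl]-3-hydroxy-2,3-dihydro-1-benzofuran-2-yl}prop-2-enal
Conditions: TEMPO (10 mol %), PhI(OAc)2 (1.1 equiv), CH2Cl2, rt
Reagents that add atoms: none
Why: TEMPO/PhI(OAc)2 oxidation, in which the oxoammonium ion oxidises the unhindered primary allylic alcohol much faster than the flanked secondary benzylic one and stops at the aldehyde; the trans relationship at C2/C3 keeps the C3 hydroxyl from forming a lactol with the new formyl group.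

Step 10
Reactants: 14 2-{(2R,3S)-5-[(1S)-1-(tert-butyldimethylsilyloxy)ethyl]-3-hydroxy-2,3-dihydro-1-benzofuran-2-yl}prop-2-enal; 15 3-methylbutanoyl chloride (isovaleryl chloride)
Product: 16 (2R,3S)-5-[(1S)-1-(tert-butyldimethylsilyloxy)ethyl]-2-(3-oxoprop-1-en-2-yl)-2,3-dihydro-1-benzofuran-3-yl 3-methylbutanoate
Conditions: pyridine, CH2Cl2, 0 °C → rt
Reagents that add atoms: none
Why: Acylation of a secondary alcohol with an acid chloride and pyridine (nucleophilic acyl substitution); no stronger nucleophilic catalyst is used so that conjugate addition to the enal is avoided, and C3 keeps its configuration because only the O–H bond reacts.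

Step 11
Reactants: 16 (2R,3S)-5-[(1S)-1-(tert-butyldimethylsilyloxy)ethyl]-2-(3-oxoprop-1-en-2-yl)-2,3-dihydro-1-benzofuran-3-yl 3-methylbutanoate
Product: 17 (2R,3S)-5-[(1S)-1-hydroxyethyl]-2-(3-oxoprop-1-en-2-yl)-2,3-dihydro-1-benzofuran-3-yl 3-methylbutanoate
Conditions: HF·pyridine, pyridine, THF, 0 °C → rt
Reagents that add atoms: none
Why: Fluoride-mediated cleavage of a secondary silyl ether with pyridine-buffered HF·pyridine, conditions under which esters and enals normally survive and the benzylic C–O bonds should not ionise.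

Step 12
Reactants: 17 (2R,3S)-5-[(1S)-1-hydroxyethyl]-2-(3-oxoprop-1-en-2-yl)-2,3-dihydro-1-benzofuran-3-yl 3-methylbutanoate
Product: 18 (2R,3S)-5-[(1S)-1-acetoxyethyl]-2-(3-oxoprop-1-en-2-yl)-2,3-dihydro-1-benzofuran-3-yl 3-methylbutanoate
Conditions: Ac2O, pyridine, CH2Cl2, rt
Reagents that add atoms: acetic anhydride, CC(=O)OC(C)=O
Why: Acetylation with acetic anhydride and pyridine takes place at oxygen with retention at the (S) carbinol centre and completes the target.

**Compound list**

1 | 4'-hydroxyacetophenone | CC(=O)c1ccc(O)cc1 | starting material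
2 | 1-[4-(tert-butyldimethylsilyloxy)phenyl]ethan-1-one | CC(=O)c1ccc(O[Si](C)(C)C(C)(C)C)cc1 | intermediate
3 | (1S)-1-[4-(tert-butyldimethylsilyloxy)phenyl]ethan-1-ol | C[C@H](O)c1ccc(O[Si](C)(C)C(C)(C)C)cc1 | intermediate
4 | tert-butyl{4-[(1S)-1-(tert-butyldimethylsilyloxy)ethyl]phenoxy}dimethylsilane | C[C@H](O[Si](C)(C)C(C)(C)C)c1ccc(O[Si](C)(C)C(C)(C)C)cc1 | intermediate
5 | 4-[(1S)-1-(tert-butyldimethylsilyloxy)ethyl]phenol | C[C@H](O[Si](C)(C)C(C)(C)C)c1ccc(O)cc1 | intermediate
6 | 4-[(1S)-1-(tert-butyldimethylsilyloxy)ethyl]-2-(hydroxymethyl)phenol (present as its magnesium phenoxide, not isolated) | OCc1cc([C@H](C)O[Si](C)(C)C(C)(C)C)ccc1O | intermediate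
7 | 5-[(1S)-1-(tert-butyldimethylsilyloxy)ethyl]-2-hydroxybenzaldehyde | O=Cc1cc([C@H](C)O[Si](C)(C)C(C)(C)C)ccc1O | intermediate
8 | methyl 2-(hydroxymethyl)prop-2-enoate | C=C(CO)C(=O)OC | starting material
9 | methyl 2-{[(tert-butoxycarbonyl)oxy]methyl}prop-2-enoate | C=C(COC(=O)OC(C)(C)C)C(=O)OC | intermediate
10 | N-[2-(methoxycarbonyl)prop-2-en-1-yl]ammonium ylide of the catalyst, carbanion on the N-bound carbon (zwitterion, not isolated; the SMILES of 10 and 11 omit the catalyst's stereocentres, and the cage drawn is only a stand-in for that of whichever pseudoenantiomer is used) | Oc1ccc2nccc(c2c1)C3OC4(CC)C[N+]5([CH-]C(=C)C(=O)OC)CCC4CC35 | intermediate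
11 | betaine: ammonium nitrogen of the chosen catalyst bound to C2 of the (1S,2S)-1-aryl-1-hydroxy-3-(methoxycarbonyl)but-3-en-2-yl unit, aryl = 5-[(1S)-1-(tert-butyldimethylsilyloxy)ethyl]-2-oxidophenyl (zwitterion, not isolated) | Oc1ccc2nccc(c2c1)C3OC4(CC)C[N+]5([C@@H](C(=C)C(=O)OC)[C@@H](O)c6cc(ccc6[O-])[C@H](C)O[Si](C)(C)C(C)(C)C)CCC4CC35 | intermediate
12 | methyl 2-{(2R,3S)-5-[(1S)-1-(tert-butyldimethylsilyloxy)ethyl]-3-hydroxy-2,3-dihydro-1-benzofuran-2-yl}prop-2-enoate | C=C(C(=O)OC)[C@H]1Oc2ccc([C@H](C)O[Si](C)(C)C(C)(C)C)cc2[C@@H]1O | intermediate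
13 | (2R,3S)-5-[(1S)-1-(tert-butyldimethylsilyloxy)ethyl]-2-(3-hydroxyprop-1-en-2-yl)-2,3-dihydro-1-benzofuran-3-ol | C=C(CO)[C@H]1Oc2ccc([C@H](C)O[Si](C)(C)C(C)(C)C)cc2[C@@H]1O | intermediate
14 | 2-{(2R,3S)-5-[(1S)-1-(tert-butyldimethylsilyloxy)ethyl]-3-hydroxy-2,3-dihydro-1-benzofuran-2-yl}prop-2-enal | C=C(C=O)[C@H]1Oc2ccc([C@H](C)O[Si](C)(C)C(C)(C)C)cc2[C@@H]1O | intermediate
15 | 3-methylbutanoyl chloride (isovaleryl chloride) | CC(C)CC(=O)Cl | starting material
16 | (2R,3S)-5-[(1S)-1-(tert-butyldimethylsilyloxy)ethyl]-2-(3-oxoprop-1-en-2-yl)-2,3-dihydro-1-benzofuran-3-yl 3-methylbutanoate | C=C(C=O)[C@H]1Oc2ccc([C@H](C)O[Si](C)(C)C(C)(C)C)cc2[C@@H]1OC(=O)CC(C)C | intermediate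
17 | (2R,3S)-5-[(1S)-1-hydroxyethyl]-2-(3-oxoprop-1-en-2-yl)-2,3-dihydro-1-benzofuran-3-yl 3-methylbutanoate | C=C(C=O)[C@H]1Oc2ccc([C@H](C)O)cc2[C@@H]1OC(=O)CC(C)C | intermediate
18 | (2R,3S)-5-[(1S)-1-acetoxyethyl]-2-(3-oxoprop-1-en-2-yl)-2,3-dihydro-1-benzofuran-3-yl 3-methylbutanoate | C=C(C=O)[C@H]1Oc2ccc([C@H](C)OC(C)=O)cc2[C@@H]1OC(=O)CC(C)C | target

**Step count and risks**

Total: 12 steps. Longest linear sequence: 11 steps (steps 1–5 and 7–12); step 6 is a one-step branch.

Steps most likely to fail:

1. Step 7 (new method). The phenoxide may be consumed by SN2' O-allylation without returning to the ylide pathway, closure may occur at the terminal alkene carbon to a seven-membered ring, or the catalyst may discriminate the aldehyde faces poorly. The fallback forms the same ring stepwise through a vinyl epoxide, using known reactions. Setting out from 7, the phenol is silylated again (TBSCl, imidazole) to 2-(tert-butyldimethylsilyloxy)-5-[(1S)-1-(tert-butyldimethylsilyloxy)ethyl]benzaldehyde F1. Wittig olefination with the phosphonium ylide generated from carbonate 9 and stoichiometric Bu3P should give methyl (3E)-4-{2-(tert-butyldimethylsilyloxy)-5-[(1S)-1-(tert-butyldimethylsilyloxy)ethyl]phenyl}-2-methylidenebut-3-enoate F2. Shi epoxidation (KHSO5, K2CO3 buffer, the L-fructose-derived ketone, sense to be confirmed) should oxidise the electron-rich styrenyl double bond and leave the electron-poor acrylate alkene, giving methyl 2-[(2S,3S)-3-{2-(tert-butyldimethylsilyloxy)-5-[(1S)-1-(tert-butyldimethylsilyloxy)ethyl]phenyl}oxiran-2-yl]prop-2-enoate F3. Cs2CO3 in DMF/H2O then frees the phenoxide, which opens the trans epoxide at the allylic carbon with inversion to the trans five-membered ring, coming back to the route at 12.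

2. Step 10. Pyridine or chloride may add to the enal and expel the C2 aryloxide (ring opening, C2 epimerisation), or acylation of the flanked C3 hydroxyl may be too slow to outrun this. The fallback installs the isovalerate before the enal exists, which also removes the need for hydroxyl discrimination in step 9. Setting out from 13, the primary hydroxyl is silylated (TESCl, imidazole, 0 °C) to (2R,3S)-5-[(1S)-1-(tert-butyldimethylsilyloxy)ethyl]-2-{3-[(triethylsilyl)oxy]prop-1-en-2-yl}-2,3-dihydro-1-benzofuran-3-ol F4. Acylation with 15 (pyridine, cat. DMAP) gives its 3-methylbutanoate F5. AcOH/THF/H2O removes the primary triethylsilyl ether only, giving (2R,3S)-5-[(1S)-1-(tert-butyldimethylsilyloxy)ethyl]-2-(3-hydroxyprop-1-en-2-yl)-2,3-dihydro-1-benzofuran-3-yl 3-methylbutanoate F6. Dess–Martin oxidation (NaHCO3 buffer) then returns to the route at 16.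

3. Step 11. Acid may ionise the benzylic C–O bonds (loss of the C3 ester with aromatisation to the benzofuran, or erosion of the side-chain centre), and fluoride or pyridine may add to the enal during desilylation. The fallback removes all silicon before the enal is made. Setting out from 13, selective silylation of the primary hydroxyl (TBSCl, imidazole, 0 °C) gives (2R,3S)-2-{3-[(tert-butyldimethylsilyl)oxy]prop-1-en-2-yl}-5-[(1S)-1-(tert-butyldimethylsilyloxy)ethyl]-2,3-dihydro-1-benzofuran-3-ol F7. Acylation with 15 (pyridine, cat. DMAP) gives its 3-methylbutanoate F8. TBAF buffered with AcOH cleaves both silyl ethers to (2R,3S)-5-[(1S)-1-hydroxyethyl]-2-(3-hydroxyprop-1-en-2-yl)-2,3-dihydro-1-benzofuran-3-yl 3-methylbutanoate F9. TEMPO/PhI(OAc)2 then oxidises only the primary allylic alcohol, coming back to the route at 17.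

**Further compounds**

F1 | step 7 | 2-(tert-butyldimethylsilyloxy)-5-[(1S)-1-(tert-butyldimethylsilyloxy)ethyl]benzaldehyde | O=Cc1cc([C@H](C)O[Si](C)(C)C(C)(C)C)ccc1O[Si](C)(C)C(C)(C)C
F2 | step 7 | methyl (3E)-4-{2-(tert-butyldimethylsilyloxy)-5-[(1S)-1-(tert-butyldimethylsilyloxy)ethyl]phenyl}-2-methylidenebut-3-enoate | C=C(C(=O)OC)/C=C/c1cc([C@H](C)O[Si](C)(C)C(C)(C)C)ccc1O[Si](C)(C)C(C)(C)C
F3 | step 7 | methyl 2-[(2S,3S)-3-{2-(tert-butyldimethylsilyloxy)-5-[(1S)-1-(tert-butyldimethylsilyloxy)ethyl]phenyl}oxiran-2-yl]prop-2-enoate | C=C(C(=O)OC)[C@@H]1O[C@H]1c2cc([C@H](C)O[Si](C)(C)C(C)(C)C)ccc2O[Si](C)(C)C(C)(C)C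
F4 | step 10 | (2R,3S)-5-[(1S)-1-(tert-butyldimethylsilyloxy)ethyl]-2-{3-[(triethylsilyl)oxy]prop-1-en-2-yl}-2,3-dihydro-1-benzofuran-3-ol | C=C(CO[Si](CC)(CC)CC)[C@H]1Oc2ccc([C@H](C)O[Si](C)(C)C(C)(C)C)cc2[C@@H]1O
F5 | step 10 | (2R,3S)-5-[(1S)-1-(tert-butyldimethylsilyloxy)ethyl]-2-{3-[(triethylsilyl)oxy]prop-1-en-2-yl}-2,3-dihydro-1-benzofuran-3-yl 3-methylbutanoate | C=C(CO[Si](CC)(CC)CC)[C@H]1Oc2ccc([C@H](C)O[Si](C)(C)C(C)(C)C)cc2[C@@H]1OC(=O)CC(C)C
F6 | step 10 | (2R,3S)-5-[(1S)-1-(tert-butyldimethylsilyloxy)ethyl]-2-(3-hydroxyprop-1-en-2-yl)-2,3-dihydro-1-benzofuran-3-yl 3-methylbutanoate | C=C(CO)[C@H]1Oc2ccc([C@H](C)O[Si](C)(C)C(C)(C)C)cc2[C@@H]1OC(=O)CC(C)C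
F7 | step 11 | (2R,3S)-2-{3-[(tert-butyldimethylsilyl)oxy]prop-1-en-2-yl}-5-[(1S)-1-(tert-butyldimethylsilyloxy)ethyl]-2,3-dihydro-1-benzofuran-3-ol | C=C(CO[Si](C)(C)C(C)(C)C)[C@H]1Oc2ccc([C@H](C)O[Si](C)(C)C(C)(C)C)cc2[C@@H]1O
F8 | step 11 | (2R,3S)-2-{3-[(tert-butyldimethylsilyl)oxy]prop-1-en-2-yl}-5-[(1S)-1-(tert-butyldimethylsilyloxy)ethyl]-2,3-dihydro-1-benzofuran-3-yl 3-methylbutanoate | C=C(CO[Si](C)(C)C(C)(C)C)[C@H]1Oc2ccc([C@H](C)O[Si](C)(C)C(C)(C)C)cc2[C@@H]1OC(=O)CC(C)C
F9 | step 11 | (2R,3S)-5-[(1S)-1-hydroxyethyl]-2-(3-hydroxyprop-1-en-2-yl)-2,3-dihydro-1-benzofuran-3-yl 3-methylbutanoate | C=C(CO)[C@H]1Oc2ccc([C@H](C)O)cc2[C@@H]1OC(=O)CC(C)C
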